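**Retrosynthetic overview**
- The target has no ring other than the two arenes. It is traced back, through two phenol deprotections, to a protected 1,3-diol and from there to a trans-4,5-diaryl-1,3-dioxane whose methylene acetal is opened hydrolytically.
- Key disconnection: the dioxane is cut to an unsymmetrical E-stilbene and two formaldehyde units (asymmetric Prins cyclisation). This forms the C2–C3 bond, the C1–O bond and one acetal C–O bond, and sets C1 and C2 together.
- The E-stilbene is cut at the aryl–vinyl bond to silyl-protected 4-vinylguaiacol (ring A) and 4-bromo-2,6-dimethoxyphenyl pivalate (ring B) by a Mizoroki–Heck coupling.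
- Feature on which the strategy rests: the O–C1–C2–C3–O 1,3-diol, in which the carbinol carbon C1 carries ring A (4-hydroxy-3-methoxyphenyl), C2 carries ring B (4-hydroxy-3,5-dimethoxyphenyl) and C3 is the CH2OH carbon. This unit is a 1,2-diaryl alkene plus one formaldehyde carbon and one oxygen.
- Ring order: only one ring is made, the 1,3-dioxane in step 4; it is reopened in step 5.

Key step: step 4

Assumption: the acid of step 4 is taken to be the BINOL-derived imino-imidodiphosphoric acid (ArO)2P(=O)–NH–P(=NSO2CF3)(OAr)2, each (ArO)2 being 3,3'-bis(2,4,6-triethylphenyl)-1,1'-binaphthalene-2,2'-diolate; the route is written for a single antipode of the acid (both BINOL units of like configuration), and since the face it selects on a 1,2-diaryl alkene cannot be predicted with certainty, a small comparison run fixes the antipode that leads to the (4S,5S)-dioxane (the bis(N-triflyl) imidodiphosphorimidate congener is held in reserve if more acidity is needed).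

**Step 1**
Reactants: 1 2-methoxy-4-vinylphenol (4-vinylguaiacol)
Product: 2 triisopropyl(2-methoxy-4-vinylphenoxy)silane
Conditions: TIPSCl, imidazole, DMF, rt
Reagents that add atoms: triisopropylsilyl chloride, CC(C)[Si](Cl)(C(C)C)C(C)C
Why: Imidazole-promoted O-silylation of the phenol leaves the vinyl group untouched and installs a bulky aryl silyl ether that should survive the amine base of step 3 and the anhydrous acids of steps 4 and 5 while keeping the ring A oxygen a conjugating donor.

**Step 2**
Reactants: 3 4-bromo-2,6-dimethoxyphenol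
Product: 4 4-bromo-2,6-dimethoxyphenyl pivalate
Conditions: PivCl, Et3N, DMAP (cat.), CH2Cl2, 0 °C → rt
Reagents that add atoms: pivaloyl chloride, CC(C)(C)C(=O)Cl
Why: DMAP-catalysed O-acylation of the hindered phenol gives an ester that withdraws the ring B oxygen lone pair from the ring and is stable to the conditions of steps 3 to 5.

**Step 3**
Reactants: 2 triisopropyl(2-methoxy-4-vinylphenoxy)silane; 4 4-bromo-2,6-dimethoxyphenyl pivalate
Product: 5 2,6-dimethoxy-4-[(E)-2-(3-methoxy-4-triisopropylsilyloxyphenyl)ethenyl]phenyl pivalate (the E-stilbene)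
Conditions: Pd2(dba)3 (cat.), [HP(t-Bu)3]BF4 (cat.), Cy2NMe, 1,4-dioxane, rt → 50 °C
Reagents that add atoms: none
Why: Mizoroki–Heck reaction in which oxidative addition of the aryl bromide to zerovalent palladium, syn-carbopalladation with the aryl group delivered to the terminal alkene carbon and syn β-hydride elimination should give the E-stilbene, the mild amine base leaving silyl ether and pivalate intact.

**Step 4**
Reactants: 5 the E-stilbene; 6 formaldehyde (used as paraformaldehyde)
Product: 7 4-[(4S,5S)-4-(3-methoxy-4-triisopropylsilyloxyphenyl)-1,3-dioxan-5-yl]-2,6-dimethoxyphenyl pivalate (trans-4,5-diaryl-1,3-dioxane)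
Conditions: (CH2O)n (excess), chiral imino-imidodiphosphoric acid (5 mol%, the enantiomer that gives (4S,5S)-7), CHCl3–cyclohexane, 0 °C → rt
Reagents that add atoms: formaldehyde 6 (two units, from paraformaldehyde), C=O
Why: Proposed new method: formaldehyde released from paraformaldehyde is protonated inside the chiral ion pair, most plausibly as its hydroxymethyl-extended oxocarbenium HOCH2OCH2+, and bonds through carbon to C2 of stilbene 5 while positive charge builds up at C1, onto which the terminal hydroxyl oxygen then closes in a concerted but strongly asynchronous suprafacial addition. The closest known reaction type is the confined-Brønsted-acid-catalysed asymmetric Prins reaction of styrenes with paraformaldehyde to 4-aryl-1,3-dioxanes, together with the classical trans-selective Prins dioxane synthesis from (E)-propenylarenes; a 1,2-diaryl alkene has not been shown in the asymmetric version. The 1,3-dioxane ring closes by 6-exo-trig attack of the hydroxymethoxy oxygen on the benzylic, para-quinoid C1 centre through a chair with both aryl groups equatorial. C4 and C5 are created together: their trans relation follows from suprafacial addition across the E double bond (and is also the diequatorial outcome should the cation have a finite lifetime), and their absolute configuration from the alkene face left open by the confined chiral counter-anion. The step needs regioselectivity for C–C bond formation at C2 and C–O bond formation at C1, secured by the contrast between ring A, whose in-plane 4-silyloxy group stabilises the C1 cation, and ring B, whose 4-oxygen is acylated and twisted out of conjugation by the two flanking methoxy groups; it also needs chemoselectivity for the alkene over the arene positions, secured by the much higher nucleophilicity of the para-oxygenated styrenyl double bond. The silyl ether and the pivalate offer no site for the anhydrous acid and should pass unchanged.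

**Step 5**
Reactants: 7 the trans-4,5-diaryl-1,3-dioxane
Product: 9 4-[(1S,2S)-1,3-dihydroxy-1-(3-methoxy-4-triisopropylsilyloxyphenyl)propan-2-yl]-2,6-dimethoxyphenyl pivalate, via N-(alkoxymethyl)bipyridinium triflate 8 (not isolated)
Conditions: Me3SiOTf, 2,2'-bipyridyl, CH2Cl2, 0 °C; then H2O, rt
Reagents that add atoms: none
Why: Silyl triflate–bipyridyl cleavage of a methylene acetal, in which the buffered silyl triflate silylates the less hindered acetal oxygen (on C3), the ring opens to an oxocarbenium ion that bipyridyl captures as pyridinium salt 8, and water then hydrolyses the N,O-acetal and the trimethylsilyl ether; no bond to C1 or C2 is broken, so both stereocentres should be retained.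

**Step 6**
Reactants: 9 the silyl- and pivaloyl-protected 1,3-diol
Product: 10 (1S,2S)-2-(4-hydroxy-3,5-dimethoxyphenyl)-1-(3-methoxy-4-triisopropylsilyloxyphenyl)propane-1,3-diol
Conditions: NaOMe, MeOH, 0 °C → rt; AcOH quench
Reagents that add atoms: none
Why: Zemplén-type methanolysis cleaves the aryl pivalate because the phenoxide is a good leaving group, and it is run while ring A is still silylated so that no para-quinone methide can form from the benzylic alcohol under base.

**Step 7**
Reactants: 10 the ring A silyl ether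
Product: 11 (1S,2S)-2-(4-hydroxy-3,5-dimethoxyphenyl)-1-(4-hydroxy-3-methoxyphenyl)propane-1,3-diol (target)
Conditions: Bu4NF, AcOH, THF, 0 °C
Reagents that add atoms: none
Why: Fluoride-induced cleavage of the aryl Si–O bond, driven by Si–F bond strength, with the acetic acid buffer protecting the freed para-hydroxybenzylic alcohol from base-induced quinone methide formation so that the C1 configuration is kept.

**Compound list**
1 | 2-methoxy-4-vinylphenol (4-vinylguaiacol) | COc1cc(C=C)ccc1O | starting material
2 | triisopropyl(2-methoxy-4-vinylphenoxy)silane | COc1cc(C=C)ccc1O[Si](C(C)C)(C(C)C)C(C)C | intermediate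
3 | 4-bromo-2,6-dimethoxyphenol | COc1cc(Br)cc(OC)c1O | starting material
4 | 4-bromo-2,6-dimethoxyphenyl pivalate | COc1cc(Br)cc(OC)c1OC(=O)C(C)(C)C | intermediate
5 | 2,6-dimethoxy-4-[(E)-2-(3-methoxy-4-triisopropylsilyloxyphenyl)ethenyl]phenyl pivalate | COc1cc(/C=C/c2cc(OC)c(OC(=O)C(C)(C)C)c(OC)c2)ccc1O[Si](C(C)C)(C(C)C)C(C)C | intermediate
6 | formaldehyde (used as paraformaldehyde) | C=O | starting material
7 | 4-[(4S,5S)-4-(3-methoxy-4-triisopropylsilyloxyphenyl)-1,3-dioxan-5-yl]-2,6-dimethoxyphenyl pivalate | COc1cc([C@@H](OCOC3)[C@H]3c2cc(OC)c(OC(=O)C(C)(C)C)c(OC)c2)ccc1O[Si](C(C)C)(C(C)C)C(C)C | intermediate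
8 | 1-{[(1S,2S)-2-(3,5-dimethoxy-4-pivaloyloxyphenyl)-1-(3-methoxy-4-triisopropylsilyloxyphenyl)-3-(trimethylsilyloxy)propoxy]methyl}-2-(pyridin-2-yl)pyridinium triflate | COc1cc([C@@H](OC[n+]2ccccc2-c2ccccn2)[C@H](CO[Si](C)(C)C)c2cc(OC)c(OC(=O)C(C)(C)C)c(OC)c2)ccc1O[Si](C(C)C)(C(C)C)C(C)C.[O-]S(=O)(=O)C(F)(F)F | intermediate (not isolated)
9 | 4-[(1S,2S)-1,3-dihydroxy-1-(3-methoxy-4-triisopropylsilyloxyphenyl)propan-2-yl]-2,6-dimethoxyphenyl pivalate | COc1cc([C@@H](O)[C@H](CO)c2cc(OC)c(OC(=O)C(C)(C)C)c(OC)c2)ccc1O[Si](C(C)C)(C(C)C)C(C)C | intermediate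
10 | (1S,2S)-2-(4-hydroxy-3,5-dimethoxyphenyl)-1-(3-methoxy-4-triisopropylsilyloxyphenyl)propane-1,3-diol | COc1cc([C@@H](O)[C@H](CO)c2cc(OC)c(O)c(OC)c2)ccc1O[Si](C(C)C)(C(C)C)C(C)C | intermediate
11 | (1S,2S)-2-(4-hydroxy-3,5-dimethoxyphenyl)-1-(4-hydroxy-3-methoxyphenyl)propane-1,3-diol | COc1cc([C@@H](O)[C@H](CO)c2cc(OC)c(O)c(OC)c2)ccc1O | target

**Step count**
Total: 7 steps. Longest linear sequence: 6 steps (steps 1, 3, 4, 5, 6, 7 from 1; equally steps 2, 3, 4, 5, 6, 7 from 3).

**Steps most likely to fail**

Step 4 (carries the label). What may go wrong: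
- slow turnover or weak facial discrimination of a 1,2-diaryl alkene inside the confined acid;
- erosion of the regiochemistry;
- acid-induced oligomerisation.

The fallback uses known aldol chemistry, sets out from styrene 2 and comes back to the route at diol 9.
- Oxidative cleavage of the vinyl group of 2 (OsO4 cat., NaIO4, 2,6-lutidine, dioxane–H2O) gives 3-methoxy-4-(triisopropylsilyloxy)benzaldehyde F1 (equally at hand by silylation of vanillin).
- Commercial 4-hydroxy-3,5-dimethoxyphenylacetic acid is pivaloylated on the phenol (PivCl, aq NaOH, THF, 0 °C) to [3,5-dimethoxy-4-(pivaloyloxy)phenyl]acetic acid F2.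
- F2 is activated as [3,5-dimethoxy-4-(pivaloyloxy)phenyl]acetic pivalic anhydride F3 (PivCl, Et3N, THF, −20 °C, used in the flask) and treated with (S)-4-benzyloxazolidin-2-one and LiCl to give (S)-4-benzyl-3-{[3,5-dimethoxy-4-(pivaloyloxy)phenyl]acetyl}oxazolidin-2-one F4.
- The magnesium-chloride-catalysed anti-aldol reaction of this Evans imide with F1 (MgCl2, Et3N, Me3SiCl, EtOAc, rt) should give the O-trimethylsilyl (2R,3S)-anti-aldol adduct F5. The chelated Z-enolate is approached opposite to the benzyl group, and this sense maps onto (1S,2S) of the route.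
- Work-up with 1 M HCl in THF at 0 °C frees the (2R,3S)-β-hydroxy imide F6, and NaBH4 in THF–H2O at 0 °C removes the auxiliary reductively to give 9.

Step 5. What may go wrong: ionisation of the benzylic C1–O bond, assisted by the para-silyloxy group under the silyl triflate, with epimerisation at C1 or elimination; or incomplete hydrolysis of the pyridinium N,O-acetal.

The fallback makes ring A a poor donor before the acetal is touched; it sets out from dioxane 7 and comes back at target 11.
- Bu4NF/AcOH in THF at 0 °C gives 4-[(4S,5S)-4-(4-hydroxy-3-methoxyphenyl)-1,3-dioxan-5-yl]-2,6-dimethoxyphenyl pivalate F7.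
- Ac2O/pyridine gives 4-[(4S,5S)-4-(4-acetoxy-3-methoxyphenyl)-1,3-dioxan-5-yl]-2,6-dimethoxyphenyl pivalate F8.
- Classical acetolysis of the formal (Ac2O, cat. H2SO4, 0 °C) should give 4-[(1S,2S)-3-acetoxy-1-(acetoxymethoxy)-1-(4-acetoxy-3-methoxyphenyl)propan-2-yl]-2,6-dimethoxyphenyl pivalate F9. Its regioisomer, with the acetoxymethyl group on the C3 oxygen, converges in the next operation.
- NaOMe in MeOH then removes the acetates, the formaldehyde hemiacetal and the pivalate in one operation to give 11.

Step 3. What may go wrong: competing arylation at the internal alkene carbon (1,1-diarylethene) and polymerisation of the electron-rich styrene.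

The fallback fixes the regiochemistry through a C–B bond; it sets out from styrene 2 and comes back at stilbene 5.
- Cross-metathesis of 2 with vinylboronic acid pinacol ester (second-generation Grubbs catalyst, CH2Cl2, 40 °C) gives (E)-2-[2-(3-methoxy-4-triisopropylsilyloxyphenyl)ethenyl]-4,4,5,5-tetramethyl-1,3,2-dioxaborolane F10.
- Suzuki–Miyaura coupling of F10 with bromide 4 (PdCl2(dppf), K3PO4, THF–H2O, 60 °C) gives 5.

**Further compounds**
F1 | step 4 | 3-methoxy-4-(triisopropylsilyloxy)benzaldehyde | COc1cc(C=O)ccc1O[Si](C(C)C)(C(C)C)C(C)C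
F2 | step 4 | [3,5-dimethoxy-4-(pivaloyloxy)phenyl]acetic acid | COc1cc(CC(=O)O)cc(OC)c1OC(=O)C(C)(C)C
F3 | step 4 | [3,5-dimethoxy-4-(pivaloyloxy)phenyl]acetic pivalic anhydride | COc1cc(CC(=O)OC(=O)C(C)(C)C)cc(OC)c1OC(=O)C(C)(C)C
F4 | step 4 | (S)-4-benzyl-3-{[3,5-dimethoxy-4-(pivaloyloxy)phenyl]acetyl}oxazolidin-2-one | COc1cc(CC(=O)N2[C@@H](Cc3ccccc3)COC2=O)cc(OC)c1OC(=O)C(C)(C)C
F5 | step 4 | (S)-4-benzyl-3-[(2R,3S)-2-(3,5-dimethoxy-4-pivaloyloxyphenyl)-3-(3-methoxy-4-triisopropylsilyloxyphenyl)-3-(trimethylsilyloxy)propanoyl]oxazolidin-2-one | COc1cc([C@@H](O[Si](C)(C)C)[C@H](C(=O)N3[C@@H](Cc4ccccc4)COC3=O)c2cc(OC)c(OC(=O)C(C)(C)C)c(OC)c2)ccc1O[Si](C(C)C)(C(C)C)C(C)C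
F6 | step 4 | (S)-4-benzyl-3-[(2R,3S)-2-(3,5-dimethoxy-4-pivaloyloxyphenyl)-3-hydroxy-3-(3-methoxy-4-triisopropylsilyloxyphenyl)propanoyl]oxazolidin-2-one | COc1cc([C@@H](O)[C@H](C(=O)N3[C@@H](Cc4ccccc4)COC3=O)c2cc(OC)c(OC(=O)C(C)(C)C)c(OC)c2)ccc1O[Si](C(C)C)(C(C)C)C(C)C
F7 | step 5 | 4-[(4S,5S)-4-(4-hydroxy-3-methoxyphenyl)-1,3-dioxan-5-yl]-2,6-dimethoxyphenyl pivalate | COc1cc([C@@H](OCOC3)[C@H]3c2cc(OC)c(OC(=O)C(C)(C)C)c(OC)c2)ccc1O
F8 | step 5 | 4-[(4S,5S)-4-(4-acetoxy-3-methoxyphenyl)-1,3-dioxan-5-yl]-2,6-dimethoxyphenyl pivalate | COc1cc([C@@H](OCOC3)[C@H]3c2cc(OC)c(OC(=O)C(C)(C)C)c(OC)c2)ccc1OC(C)=O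
F9 | step 5 | 4-[(1S,2S)-3-acetoxy-1-(acetoxymethoxy)-1-(4-acetoxy-3-methoxyphenyl)propan-2-yl]-2,6-dimethoxyphenyl pivalate | COc1cc([C@@H](OCOC(C)=O)[C@H](COC(C)=O)c2cc(OC)c(OC(=O)C(C)(C)C)c(OC)c2)ccc1OC(C)=O
F10 | step 3 | (E)-2-[2-(3-methoxy-4-triisopropylsilyloxyphenyl)ethenyl]-4,4,5,5-tetramethyl-1,3,2-dioxaborolane | COc1cc(/C=C/B2OC(C)(C)C(C)(C)O2)ccc1O[Si](C(C)C)(C(C)C)C(C)C
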